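If you want to know what this flask holds of target and crystals together at the end, watch the starting material, which leaves by two exits.

starting material 0.054 M; reagent 2.00 equiv; time 20 h

    starting material → intermediate A (k1 = 0.022 /h)
    starting material → target (k2 = 0.020 /h)
    intermediate A → side product A (k3 = 0.046 /h)
    reagent + intermediate A → intermediate B (k4 = 0.30 /M/h)
    reagent + intermediate B → side product B (k5 = 0.018 /M/h)
    crystals ⇌ target, rate k6*(cs6 - [target]) while solid is left; crystals form when [target] > cs6 (cs6 = 1.7 mM, k6 = 0.21 /h)

- what is said of target includes crystals
- crystals is a solid; its amount is given per volume of the solution
- run time (flask): 20 h

- the target and crystals together standing at 20 h, as a percentage of the starting material charged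
- the change that raises the amount of target and crystals together at 20 h, in percent of the starting material charged most ("none" if none brings more than 2 percentage points) (delta / gamma / eta / none)
- amount of target and crystals together at 20 h, in percent of the starting material charged, after delta

- delta: doubling the solubility in step 6, all else as stated
- gamma: doubling the dissolution coefficient of step 6, all else as stated
- eta: doubling the amount of reagent, all else as stated

Take first the step to target alone, at 0.020 /h. Target forms at that constant times the fraction of starting material left, so target at 20 h is the constant times the time times the mean fraction left. Put the mid-run fraction, 81.9%, in place of the mean and you get 32.7%; the exact curve gives 33.0%, an error of 0.22 percentage points.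

Now add the exit to intermediate A, at 0.022 /h. Starting material leaves at 0.0420 /h, the mid-run fraction falls to 65.7%, and the same reckoning gives 26.3%. The exact mean, 67.7%, stands higher than the mid-run value, and the error grows to 0.78 points. Written out, the exact mean leaves a simpler product. Of whatever starting material is used, 47.6% goes to target, and this target share, the constant of the target step over the sum of both exits, is what is usually called the selectivity. With 56.8% used, that gives 27.1%.

Then come the steps that start from intermediate A and intermediate B, and none of them feeds starting material or target. The reagent enters at those steps, downstream of both exits, so in my reckoning doubling it leaves the total where it was. Crystals exchange with dissolved target, and the count takes the two together, so in my reckoning doubling the solubility or doubling the dissolution coefficient of the crystal step moves target between its two forms and leaves the total where it was. So my reckoning stays at 27.1%, with no useful change among the doublings, and 27.1% after doubling the solubility.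

The forecast gives 27.06%, none and 27.06%, on the ground that “Crystallisation only shifts material between dissolved target and crystals”.

The flask gives 27.1%, best change none, and 27.1% after doubling the solubility. That doubling moves the total by 0 points, though crystals hold 19.0% of the 27.1% at 20.0 h. This flask has 43% of its starting material left then, and the target share times what has gone comes to 27.1% of the charge. Read at 3.0 d, the same charge has 4.86% of its starting material left, the target share times what has gone comes to 45.3% of the charge, and that flask shows 45.3%.

The constants are made up; what happens was integrated by code.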